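The route rests on disconnecting C9–C10. C10 is C2 of the 3(2H)-furanone ring (O–C10–C1(=O)–C2=C3), so loss of its proton gives an aromatic 3-oxidofuran, and C10 of that anion can displace a primary iodide on C9. This single operation closes the ten-membered carbocycle C1–C10 (nine-membered when traced through the furanone oxygen) and creates the quaternary C10 stereocentre. The precursor is a cis-4,5-disubstituted γ-lactone (ring O–C6–C7–C11–C12) that carries the C8(OTBS)–C9H2I arm on C7 and, on C6, the Z-C4=C5 alkene bearing C15H2OPMB and the 2-methyl-3(2H)-furanone; it is used as a mixture of C10 epimers.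

Key step: step 15

Remark: germacrane numbering is used for atoms (C11/C13 = lactone α-carbon and its methylene, C14 = methyl on C10, C15 = CH2O on C4); the target SMILES is read as 4Z,6S,7R,8R,10R, i.e. with H6 and H7 on the same face (cis-fused lactone).

Step 1
Reactants: 1 dimethyl (S)-malate
Product: 2 methyl (3S)-3,4-dihydroxybutanoate
Conditions: BH3·SMe2 (1.0 equiv), NaBH4 (5 mol %), THF, 0 °C to rt; MeOH quench
Reagents that add atoms: none
Why: Chemoselective borane reduction of an α-hydroxy ester, in which the alkoxyborane formed at the C8 hydroxyl delivers hydride under borohydride catalysis only to the neighbouring ester (future C9); the C8 stereocentre is taken from L-malate.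

Step 2
Reactants: 2 methyl (3S)-3,4-dihydroxybutanoate
Product: 3 methyl (3S)-3-hydroxy-4-(triphenylmethoxy)butanoate
Conditions: Ph3CCl, Et3N, DMAP (cat.), CH2Cl2, 0 °C to rt
Reagents that add atoms: chlorotriphenylmethane (trityl chloride), ClC(c1ccccc1)(c1ccccc1)c1ccccc1
Why: Selective tritylation of the primary hydroxyl on steric grounds, giving a base-stable, non-migrating C9 ether and leaving the C8 hydroxyl free for the next step.

Step 3
Reactants: 3 methyl (3S)-3-hydroxy-4-(triphenylmethoxy)butanoate; 4 allyl bromide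
Product: 6 methyl (2R,3S)-3-hydroxy-2-(prop-2-en-1-yl)-4-(triphenylmethoxy)butanoate, via dilithium dianion 5 (not isolated)
Conditions: LiN(i-Pr)2 (2.2 equiv), THF, −78 to −20 °C; then 4, DMPU, −78 to −20 °C
Reagents that add atoms: none
Why: Fráter–Seebach alkylation, in which the lithium alkoxide–enolate chelate is attacked on the face remote from the CH2OTr group, so C7 should be set anti to the C8 oxygen; the allyl group is the masked C11–C12 carboxymethyl unit.

Step 4
Reactants: 6 allylated hydroxy ester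
Product: 7 (2R,3S)-3-hydroxy-N-methoxy-N-methyl-2-(prop-2-en-1-yl)-4-(triphenylmethoxy)butanamide
Conditions: MeNH(OMe)·HCl, i-PrMgCl, THF, −20 to 0 °C
Reagents that add atoms: N,O-dimethylhydroxylamine hydrochloride, CNOC.Cl
Why: Weinreb amidation of the methyl ester with the chloromagnesium amide, a reaction that is routine for β-hydroxy esters and should leave C7 untouched because the substrate is held as its magnesium alkoxide.

Step 5
Reactants: 7 hydroxy Weinreb amide
Product: 8 (2R,3S)-3-[(tert-butyldimethylsilyl)oxy]-N-methoxy-N-methyl-2-(prop-2-en-1-yl)-4-(triphenylmethoxy)butanamide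
Conditions: TBSOTf, 2,6-lutidine, CH2Cl2, −78 to 0 °C
Reagents that add atoms: tert-butyldimethylsilyl trifluoromethanesulfonate, CC(C)(C)[Si](C)(C)OS(=O)(=O)C(F)(F)F
Why: Silylation of the hindered secondary alcohol with the silyl triflate, TBS being chosen because it must survive mild acid, carbonate and amide base until step 17.

Step 6
Reactants: 8 silylated Weinreb amide; 9 4-methoxybenzyl propargyl ether
Product: 11 (5R,6S)-6-[(tert-butyldimethylsilyl)oxy]-1-[(4-methoxyphenyl)methoxy]-5-(prop-2-en-1-yl)-7-(triphenylmethoxy)hept-2-yn-4-one, via lithium acetylide 10 (not isolated)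
Conditions: 9, n-BuLi, THF, −78 °C; then 8, −78 to 0 °C; aq. NH4Cl
Reagents that add atoms: none
Why: Weinreb ketone synthesis, in which the chelated tetrahedral adduct collapses only on quench, so the acetylide adds once and the β-silyloxy ynone is not exposed to base.

Step 7
Reactants: 11 ynone
Product: 12 (4R,5S,6S)-6-[(tert-butyldimethylsilyl)oxy]-1-[(4-methoxyphenyl)methoxy]-5-(prop-2-en-1-yl)-7-(triphenylmethoxy)hept-2-yn-4-ol
Conditions: Ru[(R,R)-TsDPEN](p-cymene) (5 mol %), i-PrOH, rt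
Reagents that add atoms: none
Why: Noyori asymmetric transfer hydrogenation of an alkynyl ketone, in which the (R,R)-ligand directs hydride to the face that gives the C6 alcohol anti to the allyl branch, a sense the Felkin–Anh preference of C7 should reinforce, under base-free and borane-free conditions that spare the alkene.

Step 8
Reactants: 12 propargylic alcohol
Product: 14 (2Z,4R,5S,6S)-6-[(tert-butyldimethylsilyl)oxy]-2-iodo-1-[(4-methoxyphenyl)methoxy]-5-(prop-2-en-1-yl)-7-(triphenylmethoxy)hept-2-en-4-ol, via cyclic vinylalanate 13 (not isolated)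
Conditions: NaAlH2(OCH2CH2OCH3)2 (Red-Al), THF, 0 °C to rt; then I2, THF, −78 °C; cold aq. Na2S2O3, then aq. potassium sodium tartrate
Reagents that add atoms: iodine, II
Why: Hydroxyl-directed trans-hydroalumination places aluminium on C4 in a five-membered alkoxyalanate and iodinolysis with retention gives the Z-iodoalkene with C6 and iodine cis, which is the geometry C3 will inherit; the cold reductive quench removes iodine before the free alcohol could undergo iodoetherification with the allyl group.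

Step 9
Reactants: 14 Z-iodoalkenol
Product: 17 (4S,5R)-4-[(1S)-1-[(tert-butyldimethylsilyl)oxy]-2-(triphenylmethoxy)ethyl]-5-[(1Z)-2-iodo-3-[(4-methoxyphenyl)methoxy]prop-1-en-1-yl]oxolan-2-ol (anomer mixture), via triol 15 (not isolated), via hydroxy aldehyde 16 (not isolated)
Conditions: OsO4 (2 mol %), NaIO4, 2,6-lutidine, dioxane/H2O (3:1), rt
Reagents that add atoms: osmium tetroxide, O=[Os](=O)(=O)=O (oxygen carrier, regenerated by sodium periodate, [Na+].[O-]I(=O)(=O)=O)
Why: Lemieux–Johnson cleavage is selective for the monosubstituted alkene over the hindered, electron-poor iodoalkene, and the C12 aldehyde is trapped at once by the C6 hydroxyl as the five-membered lactol, in which the C5 and C8 substituents are cis as fixed in steps 3 and 7.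

Step 10
Reactants: 17 lactol
Product: 18 (4S,5R)-4-[(1S)-1-[(tert-butyldimethylsilyl)oxy]-2-(triphenylmethoxy)ethyl]-5-[(1Z)-2-iodo-3-[(4-methoxyphenyl)methoxy]prop-1-en-1-yl]oxolan-2-one
Conditions: TEMPO (cat.), PhI(OAc)2, NaHCO3, CH2Cl2, rt
Reagents that add atoms: none
Why: Oxoammonium-mediated oxidation of the lactol to the γ-lactone under buffered conditions that should spare the PMB and trityl ethers and the vinyl iodide.

Step 11
Reactants: 18 iodoalkenyl lactone; 19 but-3-yn-2-ol (racemic)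
Product: 20 (4S,5S)-4-[(1S)-1-[(tert-butyldimethylsilyl)oxy]-2-(triphenylmethoxy)ethyl]-5-[(1Z)-6-hydroxy-2-{[(4-methoxyphenyl)methoxy]methyl}-3-oxohept-1-en-4-yn-1-yl]oxolan-2-one (carbinol epimers)
Conditions: PdCl2(PPh3)2 (5 mol %), CuI (5 mol %), Et3N, THF, CO (1 atm), rt, slow addition of 19
Reagents that add atoms: carbon monoxide, [C-]#[O+]
Why: Carbonylative Sonogashira coupling, in which oxidative addition of the vinyl iodide to zerovalent palladium with retention, CO insertion and capture of the acylpalladium by the copper acetylide should give the cross-conjugated ynone with C3 cis to C6.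

Step 12
Reactants: 20 hydroxy ynone
Product: 22 (4S,5S)-4-[(1S)-1-[(tert-butyldimethylsilyl)oxy]-2-(triphenylmethoxy)ethyl]-5-[(1Z)-3-[(4-methoxyphenyl)methoxy]-2-(5-methyl-4-oxo-4,5-dihydrofuran-2-yl)prop-1-en-1-yl]oxolan-2-one (C10 epimers), via enaminone 21 (not isolated)
Conditions: Et2NH (1.5 equiv), EtOH/THF, 0 °C; then AcOH/THF/H2O (3:1:1), rt
Reagents that add atoms: water, O (its oxygen becomes the C1 carbonyl oxygen; the former C3 carbonyl oxygen leaves as water)
Why: Amine-mediated conversion of a 4-hydroxy-2-ynone into a 3(2H)-furanone, in which conjugate addition of diethylamine gives the enaminone and mild aqueous acid hydrolyses it to the 1,3-diketone, which cyclodehydrates through the C10 hydroxyl; the acid is too weak to cleave the trityl, TBS or PMB ethers.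

Step 13
Reactants: 22 furanone trityl ether
Product: 23 (4S,5S)-4-[(1S)-1-[(tert-butyldimethylsilyl)oxy]-2-hydroxyethyl]-5-[(1Z)-3-[(4-methoxyphenyl)methoxy]-2-(5-methyl-4-oxo-4,5-dihydrofuran-2-yl)prop-1-en-1-yl]oxolan-2-one (C10 epimers)
Conditions: camphorsulfonic acid (0.1 equiv), MeOH/CH2Cl2 (1:2), 0 °C
Reagents that add atoms: none
Why: Acid-catalysed transfer of the trityl cation to methanol frees the primary C9 alcohol, while the hindered secondary TBS ether and the PMB ether should remain at this acidity and temperature.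

Step 14
Reactants: 23 primary alcohol
Product: 24 (4S,5S)-4-[(1S)-1-[(tert-butyldimethylsilyl)oxy]-2-iodoethyl]-5-[(1Z)-3-[(4-methoxyphenyl)methoxy]-2-(5-methyl-4-oxo-4,5-dihydrofuran-2-yl)prop-1-en-1-yl]oxolan-2-one (key-step precursor; C10 epimers)
Conditions: PPh3, I2, imidazole (premixed), CH2Cl2, 0 °C
Reagents that add atoms: iodine, II
Why: Garegg–Samuelsson (Appel-type) iodination of the primary alcohol through its alkoxyphosphonium iodide, with the phosphine consumed by iodine beforehand so that no free phosphine can add to the dienyl furanone.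

Step 15
Reactants: 24 iodo lactone with 2-methyl-3(2H)-furanone
Product: 26 (4Z,6S,7S,8R,10R)-8-[(tert-butyldimethylsilyl)oxy]-15-[(4-methoxyphenyl)methoxy]-1-oxo-3,10-epoxy-13-norgermacra-2,4-dien-12,6-olide, via cesium 3-oxidofuran 25 (not isolated)
Conditions: Cs2CO3 (3 equiv), DMF (0.003 M, syringe-pump addition of 24), 25 to 40 °C
Reagents that add atoms: none
Why: Proposed new method: Cs2CO3 removes the C10 proton, both C10 epimers of 24 giving the same planar, aromatic 3-oxidofuran 25, and C10 of this ambident anion attacks the primary iodide on C9 in an SN2 reaction that restores the furanone and creates the quaternary centre. The closest known reactions are intermolecular C2-alkylations of 2-alkyl-3(2H)-furanone enolates with alkyl halides and macrocyclising enolate alkylations; their combination in a dearomatising ring closure is new. The one new bond closes the ten-membered carbocycle C1–C10, which is the same event as closing the nine-membered oxacycle through the furanone oxygen, in an exo-tet mode (10-exo-tet counted through carbon, 9-exo-tet through oxygen). C10 is set by substrate control: the Z-C4=C5 alkene and the cis-lactone fold the C8–C9 arm over one face of the planar oxidofuran, and the bulky C8 silyloxy group is expected to stay on the outside of the forming ring, which should lead to the 10R configuration. The step needs carbon rather than oxygen alkylation and a single face of C10; the soft iodide, the loose cesium ion pair in DMF and the strain of the alternative meta-bridged 3-alkoxyfuran should favour carbon, and high dilution should suppress dimerisation.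

Step 16
Reactants: 26 bridged furanone lactone
Product: 30 (4Z,6S,7S,8R,10R)-8-[(tert-butyldimethylsilyl)oxy]-15-[(4-methoxyphenyl)methoxy]-1-oxo-3,10-epoxygermacra-2,4,11(13)-trien-12,6-olide, via lithium enolate 27 (not isolated), via Mannich base 28 (not isolated), via methiodide 29 (not isolated)
Conditions: LiN(i-Pr)2, THF, −78 °C; Me2N=CH2+ I−, −78 to 0 °C; then MeI, MeOH, rt; then aq. NaHCO3, CH2Cl2, rt
Reagents that add atoms: N,N-dimethylmethyleneiminium iodide (Eschenmoser's salt), C=[N+](C)C.[I-]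
Why: Eschenmoser α-methylenation, in which the lactone is the only enolisable carbonyl now that C10 is quaternary, its lithium enolate undergoes a Mannich reaction with the iminium salt, and quaternisation followed by elimination of trimethylamine gives the C11=C13 alkene; it is done before the tiglate is present so that no second ester competes.

Step 17
Reactants: 30 α-methylene lactone silyl ether
Product: 31 (4Z,6S,7R,8R,10R)-8-hydroxy-15-[(4-methoxyphenyl)methoxy]-1-oxo-3,10-epoxygermacra-2,4,11(13)-trien-12,6-olide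
Conditions: HF·pyridine, pyridine, THF, 0 °C to rt
Reagents that add atoms: none
Why: Fluoride-mediated cleavage of the secondary TBS ether under buffered, weakly acidic conditions that an α-methylene lactone and a PMB ether tolerate and that should not promote lactone migration to O8.

Step 18
Reactants: 31 C8 alcohol; 32 tigloyl chloride
Product: 33 (4Z,6S,7R,8R,10R)-15-[(4-methoxyphenyl)methoxy]-8-{[(2E)-2-methylbut-2-enoyl]oxy}-1-oxo-3,10-epoxygermacra-2,4,11(13)-trien-12,6-olide
Conditions: 32, pyridine, DMAP (cat.), CH2Cl2, 0 °C to rt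
Reagents that add atoms: none
Why: DMAP-catalysed acylation of the secondary alcohol with the acid chloride, using pyridine instead of a trialkylamine so that the E-geometry of the tigloyl unit is not lost through a vinylketene.

Step 19
Reactants: 33 tiglate PMB ether
Product: 34 (4Z,6S,7R,8R,10R)-15-hydroxy-8-{[(2E)-2-methylbut-2-enoyl]oxy}-1-oxo-3,10-epoxygermacra-2,4,11(13)-trien-12,6-olide (target)
Conditions: DDQ, CH2Cl2/pH 7 phosphate buffer, 0 °C
Reagents that add atoms: none
Why: Oxidative PMB cleavage, in which DDQ abstracts hydride from the electron-rich benzylic position and the oxocarbenium ion is hydrolysed, under neutral conditions that should leave both esters, the α-methylene lactone and the furanone intact.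

Compound list
1 | dimethyl (2S)-2-hydroxybutanedioate (dimethyl L-malate) | COC(=O)C[C@H](O)C(=O)OC | starting material
2 | methyl (3S)-3,4-dihydroxybutanoate | COC(=O)C[C@H](O)CO | intermediate
3 | methyl (3S)-3-hydroxy-4-(triphenylmethoxy)butanoate | COC(=O)C[C@H](O)COC(c1ccccc1)(c1ccccc1)c1ccccc1 | intermediate
4 | allyl bromide (3-bromoprop-1-ene) | C=CCBr | starting material
5 | dilithium alkoxide–enolate (dianion) of 3, not isolated | COC(O[Li])=C[C@H](O[Li])COC(c1ccccc1)(c1ccccc1)c1ccccc1 | intermediate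
6 | methyl (2R,3S)-3-hydroxy-2-(prop-2-en-1-yl)-4-(triphenylmethoxy)butanoate | COC(=O)[C@H](CC=C)[C@H](O)COC(c1ccccc1)(c1ccccc1)c1ccccc1 | intermediate
7 | (2R,3S)-3-hydroxy-N-methoxy-N-methyl-2-(prop-2-en-1-yl)-4-(triphenylmethoxy)butanamide | CON(C)C(=O)[C@H](CC=C)[C@H](O)COC(c1ccccc1)(c1ccccc1)c1ccccc1 | intermediate
8 | (2R,3S)-3-[(tert-butyldimethylsilyl)oxy]-N-methoxy-N-methyl-2-(prop-2-en-1-yl)-4-(triphenylmethoxy)butanamide | CON(C)C(=O)[C@H](CC=C)[C@H](O[Si](C)(C)C(C)(C)C)COC(c1ccccc1)(c1ccccc1)c1ccccc1 | intermediate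
9 | 1-methoxy-4-[(prop-2-yn-1-yloxy)methyl]benzene (4-methoxybenzyl propargyl ether) | C#CCOCc1ccc(OC)cc1 | starting material
10 | lithium acetylide of 9, not isolated | [Li]C#CCOCc1ccc(OC)cc1 | intermediate
11 | (5R,6S)-6-[(tert-butyldimethylsilyl)oxy]-1-[(4-methoxyphenyl)methoxy]-5-(prop-2-en-1-yl)-7-(triphenylmethoxy)hept-2-yn-4-one | C(c1ccccc1)(c1ccccc1)(c1ccccc1)OC[C@@H](O[Si](C)(C)C(C)(C)C)[C@@H](CC=C)C(=O)C#CCOCc1ccc(OC)cc1 | intermediate
12 | (4R,5S,6S)-6-[(tert-butyldimethylsilyl)oxy]-1-[(4-methoxyphenyl)methoxy]-5-(prop-2-en-1-yl)-7-(triphenylmethoxy)hept-2-yn-4-ol | C(c1ccccc1)(c1ccccc1)(c1ccccc1)OC[C@@H](O[Si](C)(C)C(C)(C)C)[C@@H](CC=C)[C@@H](O)C#CCOCc1ccc(OC)cc1 | intermediate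
13 | sodium cyclic alkoxy(alkenyl)alanate from trans-hydroalumination of 12 (Al on C4, five-membered O6–Al–C4 ring), not isolated | [Na+].COCCO[Al-]1(OCCOC)O[C@H]([C@H](CC=C)[C@@H](COC(c2ccccc2)(c2ccccc2)c2ccccc2)O[Si](C)(C)C(C)(C)C)C=C1COCc1ccc(OC)cc1 | intermediate
14 | (2Z,4R,5S,6S)-6-[(tert-butyldimethylsilyl)oxy]-2-iodo-1-[(4-methoxyphenyl)methoxy]-5-(prop-2-en-1-yl)-7-(triphenylmethoxy)hept-2-en-4-ol | C(c1ccccc1)(c1ccccc1)(c1ccccc1)OC[C@@H](O[Si](C)(C)C(C)(C)C)[C@@H](CC=C)[C@@H](O)/C=C(/COCc1ccc(OC)cc1)I | intermediate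
15 | triol from dihydroxylation of the allyl group of 14 (new carbinol centre unspecified), not isolated | C(c1ccccc1)(c1ccccc1)(c1ccccc1)OC[C@@H](O[Si](C)(C)C(C)(C)C)[C@@H](CC(O)CO)[C@@H](O)/C=C(/COCc1ccc(OC)cc1)I | intermediate
16 | hydroxy aldehyde from cleavage of 15 (C12 aldehyde), not isolated | C(c1ccccc1)(c1ccccc1)(c1ccccc1)OC[C@@H](O[Si](C)(C)C(C)(C)C)[C@@H](CC=O)[C@@H](O)/C=C(/COCc1ccc(OC)cc1)I | intermediate
17 | (4S,5R)-4-[(1S)-1-[(tert-butyldimethylsilyl)oxy]-2-(triphenylmethoxy)ethyl]-5-[(1Z)-2-iodo-3-[(4-methoxyphenyl)methoxy]prop-1-en-1-yl]oxolan-2-ol (lactol, anomer mixture) | OC1C[C@H]([C@@H](COC(c2ccccc2)(c2ccccc2)c2ccccc2)O[Si](C)(C)C(C)(C)C)[C@@H](O1)/C=C(/COCc1ccc(OC)cc1)I | intermediate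
18 | (4S,5R)-4-[(1S)-1-[(tert-butyldimethylsilyl)oxy]-2-(triphenylmethoxy)ethyl]-5-[(1Z)-2-iodo-3-[(4-methoxyphenyl)methoxy]prop-1-en-1-yl]oxolan-2-one | O=C1C[C@H]([C@@H](COC(c2ccccc2)(c2ccccc2)c2ccccc2)O[Si](C)(C)C(C)(C)C)[C@@H](O1)/C=C(/COCc1ccc(OC)cc1)I | intermediate
19 | but-3-yn-2-ol (racemic) | CC(O)C#C | starting material
20 | (4S,5S)-4-[(1S)-1-[(tert-butyldimethylsilyl)oxy]-2-(triphenylmethoxy)ethyl]-5-[(1Z)-6-hydroxy-2-{[(4-methoxyphenyl)methoxy]methyl}-3-oxohept-1-en-4-yn-1-yl]oxolan-2-one (carbinol epimers) | O=C1C[C@H]([C@@H](COC(c2ccccc2)(c2ccccc2)c2ccccc2)O[Si](C)(C)C(C)(C)C)[C@@H](O1)/C=C(/COCc1ccc(OC)cc1)C(=O)C#CC(C)O | intermediate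
21 | enaminone: adduct of diethylamine at C1 of 20 (β-diethylamino enone), not isolated | O=C1C[C@H]([C@@H](COC(c2ccccc2)(c2ccccc2)c2ccccc2)O[Si](C)(C)C(C)(C)C)[C@@H](O1)/C=C(/COCc1ccc(OC)cc1)C(=O)C=C(N(CC)CC)C(C)O | intermediate
22 | (4S,5S)-4-[(1S)-1-[(tert-butyldimethylsilyl)oxy]-2-(triphenylmethoxy)ethyl]-5-[(1Z)-3-[(4-methoxyphenyl)methoxy]-2-(5-methyl-4-oxo-4,5-dihydrofuran-2-yl)prop-1-en-1-yl]oxolan-2-one (C10 epimers) | C(c1ccccc1)(c1ccccc1)(c1ccccc1)OC[C@@H](O[Si](C)(C)C(C)(C)C)[C@H]1CC(=O)O[C@H]1/C=C(/COCc1ccc(OC)cc1)C1=CC(=O)C(C)O1 | intermediate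
23 | (4S,5S)-4-[(1S)-1-[(tert-butyldimethylsilyl)oxy]-2-hydroxyethyl]-5-[(1Z)-3-[(4-methoxyphenyl)methoxy]-2-(5-methyl-4-oxo-4,5-dihydrofuran-2-yl)prop-1-en-1-yl]oxolan-2-one (C10 epimers) | OC[C@@H](O[Si](C)(C)C(C)(C)C)[C@H]1CC(=O)O[C@H]1/C=C(/COCc1ccc(OC)cc1)C1=CC(=O)C(C)O1 | intermediate
24 | (4S,5S)-4-[(1S)-1-[(tert-butyldimethylsilyl)oxy]-2-iodoethyl]-5-[(1Z)-3-[(4-methoxyphenyl)methoxy]-2-(5-methyl-4-oxo-4,5-dihydrofuran-2-yl)prop-1-en-1-yl]oxolan-2-one (key-step precursor, C10 epimers) | IC[C@@H](O[Si](C)(C)C(C)(C)C)[C@H]1CC(=O)O[C@H]1/C=C(/COCc1ccc(OC)cc1)C1=CC(=O)C(C)O1 | intermediate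
25 | cesium 3-oxidofuran (C10 enolate) of 24, not isolated | IC[C@@H](O[Si](C)(C)C(C)(C)C)[C@H]1CC(=O)O[C@H]1/C=C(/COCc1ccc(OC)cc1)c1cc([O-])c(C)o1.[Cs+] | intermediate
26 | (4Z,6S,7S,8R,10R)-8-[(tert-butyldimethylsilyl)oxy]-15-[(4-methoxyphenyl)methoxy]-1-oxo-3,10-epoxy-13-norgermacra-2,4-dien-12,6-olide (key-step product) | C1C(=O)O[C@H]2/C=C(/COCc4ccc(OC)cc4)C3=CC(=O)[C@@](C)(C[C@@H](O[Si](C)(C)C(C)(C)C)[C@@H]12)O3 | intermediate
27 | lithium enolate of 26 (C11=C12), not isolated | C1=C(O[Li])O[C@H]2/C=C(/COCc4ccc(OC)cc4)C3=CC(=O)[C@@](C)(C[C@@H](O[Si](C)(C)C(C)(C)C)[C@@H]12)O3 | intermediate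
28 | Mannich base: 11-[(dimethylamino)methyl] derivative of 26 (C11 epimers), not isolated | CN(C)CC1C(=O)O[C@H]2/C=C(/COCc4ccc(OC)cc4)C3=CC(=O)[C@@](C)(C[C@@H](O[Si](C)(C)C(C)(C)C)[C@@H]12)O3 | intermediate
29 | trimethylammonium iodide (methiodide) of 28, not isolated | C[N+](C)(C)CC1C(=O)O[C@H]2/C=C(/COCc4ccc(OC)cc4)C3=CC(=O)[C@@](C)(C[C@@H](O[Si](C)(C)C(C)(C)C)[C@@H]12)O3.[I-] | intermediate
30 | (4Z,6S,7S,8R,10R)-8-[(tert-butyldimethylsilyl)oxy]-15-[(4-methoxyphenyl)methoxy]-1-oxo-3,10-epoxygermacra-2,4,11(13)-trien-12,6-olide | C=C1C(=O)O[C@H]2/C=C(/COCc4ccc(OC)cc4)C3=CC(=O)[C@@](C)(C[C@@H](O[Si](C)(C)C(C)(C)C)[C@@H]12)O3 | intermediate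
31 | (4Z,6S,7R,8R,10R)-8-hydroxy-15-[(4-methoxyphenyl)methoxy]-1-oxo-3,10-epoxygermacra-2,4,11(13)-trien-12,6-olide | C=C1C(=O)O[C@H]2/C=C(/COCc4ccc(OC)cc4)C3=CC(=O)[C@@](C)(C[C@@H](O)[C@@H]12)O3 | intermediate
32 | (2E)-2-methylbut-2-enoyl chloride (tigloyl chloride) | C/C=C(\C)C(Cl)=O | starting material
33 | (4Z,6S,7R,8R,10R)-15-[(4-methoxyphenyl)methoxy]-8-{[(2E)-2-methylbut-2-enoyl]oxy}-1-oxo-3,10-epoxygermacra-2,4,11(13)-trien-12,6-olide | C=C1C(=O)O[C@H]2/C=C(/COCc4ccc(OC)cc4)C3=CC(=O)[C@@](C)(C[C@@H](OC(=O)/C(C)=C/C)[C@@H]12)O3 | intermediate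
34 | (4Z,6S,7R,8R,10R)-15-hydroxy-8-{[(2E)-2-methylbut-2-enoyl]oxy}-1-oxo-3,10-epoxygermacra-2,4,11(13)-trien-12,6-olide (CNP0269689.6) | C=C1C(=O)O[C@H]2/C=C(/CO)C3=CC(=O)[C@@](C)(C[C@@H](OC(=O)/C(C)=C/C)[C@@H]12)O3 | target

Total step count: 19. Longest linear sequence: 19 steps (1 to 34); compounds 4, 9, 19 and 32 enter as commercial reagents.

Steps most likely to fail

Step 15 (the key ring closure). What may go wrong: alkylation on the oxido oxygen instead of C10, closure on the other face of the oxidofuran so that C10 is formed with the wrong configuration, or intermolecular alkylation outrunning the strained ring closure. The fallback makes the C9–C10 bond between two fragments and closes the ring at C4=C5 by metathesis, both known operations on 3(2H)-furanones; it sets out from 12 and comes back to the route at 26. Lemieux–Johnson cleavage of the allyl group of 12 (OsO4 cat., NaIO4, 2,6-lutidine) gives the alkynyl lactol F1, and TEMPO/PhI(OAc)2 oxidation gives the alkynyl lactone F2. Semihydrogenation (H2, Pd/CaCO3 poisoned with Pb(OAc)2, quinoline) gives the (Z)-alkenyl lactone F3, camphorsulfonic acid in MeOH removes the trityl group to give the primary alcohol F4, and PPh3/I2/imidazole gives the iodide F5. The furanone partner comes from commercial 2-bromoprop-2-en-1-ol: 4-methoxybenzyl trichloroacetimidate with catalytic camphorsulfonic acid gives the bromoallyl PMB ether F6, carbonylative Sonogashira coupling with 19 (conditions of step 11, 50 °C) gives the hydroxy dienynone F7, and Et2NH followed by aqueous AcOH gives the 5-alkenyl-2-methyl-3(2H)-furanone F8. Intermolecular C-alkylation of the cesium enolate of F8 (used in excess; Cs2CO3, DMF, 40 °C) with F5 gives the metathesis precursor F9 together with its C10 epimer, which is removed by chromatography. Ring-closing metathesis of F9 (second-generation Hoveyda–Grubbs catalyst, toluene, 80 °C, high dilution) forms C4=C5 as the ring-enforced Z-alkene with loss of allyl 4-methoxybenzyl ether and delivers 26.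

Step 11. What may go wrong: direct alkyne–alkenyl coupling without CO insertion, or ionisation of the allylic C6–O lactone bond by zerovalent palladium. The fallback avoids palladium and CO; it sets out from 18 and 19 and comes back at 22. Silylation of 19 (Et3SiCl, imidazole) gives the silyl ether F10, and its lithium acetylide (n-BuLi) is formylated with DMF to the ynal F11. Nozaki–Hiyama–Kishi coupling of 18 with F11 (CrCl2, NiCl2 cat., DMSO/THF, rt), which tolerates the lactone, gives the dienynol F12 as a mixture of carbinol epimers, and Dess–Martin oxidation gives the ynone F13. Under the conditions of step 12 (Et2NH, then AcOH/THF/H2O, which also cleaves the secondary triethylsilyl ether), F13 should give 22.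

Step 16. What may go wrong: the lithium enolate may add across the ring to the C1 ketone, or be lost by proton transfer from C6, before it meets the iminium salt. The fallback avoids a free lithium enolate; it sets out from 26 and comes back at 30. Soft enolisation (TBSOTf, Et3N, CH2Cl2, 0 °C) gives the silyl ketene acetal F14. Alkylation with chloromethyl phenyl sulfide under ZnBr2 catalysis gives the α-(phenylthiomethyl) lactone F15. NaIO4 (MeOH/H2O) gives the sulfoxide F16, and thermolysis (toluene, 100 °C, CaCO3) eliminates benzenesulfenic acid to give 30.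

Further compounds
F1 | step 15 | (4S,5R)-4-[(1S)-1-[(tert-butyldimethylsilyl)oxy]-2-(triphenylmethoxy)ethyl]-5-{3-[(4-methoxyphenyl)methoxy]prop-1-yn-1-yl}oxolan-2-ol (anomer mixture) | OC1C[C@H]([C@@H](COC(c2ccccc2)(c2ccccc2)c2ccccc2)O[Si](C)(C)C(C)(C)C)[C@@H](O1)C#CCOCc1ccc(OC)cc1
F2 | step 15 | (4S,5R)-4-[(1S)-1-[(tert-butyldimethylsilyl)oxy]-2-(triphenylmethoxy)ethyl]-5-{3-[(4-methoxyphenyl)methoxy]prop-1-yn-1-yl}oxolan-2-one | O=C1C[C@H]([C@@H](COC(c2ccccc2)(c2ccccc2)c2ccccc2)O[Si](C)(C)C(C)(C)C)[C@@H](O1)C#CCOCc1ccc(OC)cc1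
F3 | step 15 | (4S,5S)-4-[(1S)-1-[(tert-butyldimethylsilyl)oxy]-2-(triphenylmethoxy)ethyl]-5-{(1Z)-3-[(4-methoxyphenyl)methoxy]prop-1-en-1-yl}oxolan-2-one | O=C1C[C@H]([C@@H](COC(c2ccccc2)(c2ccccc2)c2ccccc2)O[Si](C)(C)C(C)(C)C)[C@@H](O1)/C=C\COCc1ccc(OC)cc1
F4 | step 15 | (4S,5S)-4-[(1S)-1-[(tert-butyldimethylsilyl)oxy]-2-hydroxyethyl]-5-{(1Z)-3-[(4-methoxyphenyl)methoxy]prop-1-en-1-yl}oxolan-2-one | O=C1C[C@H]([C@@H](CO)O[Si](C)(C)C(C)(C)C)[C@@H](O1)/C=C\COCc1ccc(OC)cc1
F5 | step 15 | (4S,5S)-4-[(1S)-1-[(tert-butyldimethylsilyl)oxy]-2-iodoethyl]-5-{(1Z)-3-[(4-methoxyphenyl)methoxy]prop-1-en-1-yl}oxolan-2-one | O=C1C[C@H]([C@@H](CI)O[Si](C)(C)C(C)(C)C)[C@@H](O1)/C=C\COCc1ccc(OC)cc1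
F6 | step 15 | 1-{[(2-bromoprop-2-en-1-yl)oxy]methyl}-4-methoxybenzene | C=C(Br)COCc1ccc(OC)cc1
F7 | step 15 | 6-hydroxy-2-{[(4-methoxyphenyl)methoxy]methyl}hept-1-en-4-yn-3-one (racemic) | C=C(COCc1ccc(OC)cc1)C(=O)C#CC(C)O
F8 | step 15 | 5-{3-[(4-methoxyphenyl)methoxy]prop-1-en-2-yl}-2-methylfuran-3(2H)-one (racemic) | C=C(COCc1ccc(OC)cc1)C1=CC(=O)C(C)O1
F9 | step 15 | (4S,5S)-4-[(1R)-1-[(tert-butyldimethylsilyl)oxy]-2-[(2R)-5-{3-[(4-methoxyphenyl)methoxy]prop-1-en-2-yl}-2-methyl-3-oxo-2,3-dihydrofuran-2-yl]ethyl]-5-{(1Z)-3-[(4-methoxyphenyl)methoxy]prop-1-en-1-yl}oxolan-2-one | C=C(COCc1ccc(OC)cc1)C1=CC(=O)[C@@](C)(C[C@@H](O[Si](C)(C)C(C)(C)C)[C@H]2CC(=O)O[C@H]2/C=C\COCc2ccc(OC)cc2)O1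
F10 | step 11 | triethyl[(but-3-yn-2-yl)oxy]silane (racemic) | CC(O[Si](CC)(CC)CC)C#C
F11 | step 11 | 4-[(triethylsilyl)oxy]pent-2-ynal (racemic) | CC(O[Si](CC)(CC)CC)C#CC=O
F12 | step 11 | (4S,5S)-4-[(1S)-1-[(tert-butyldimethylsilyl)oxy]-2-(triphenylmethoxy)ethyl]-5-[(1Z)-3-hydroxy-2-{[(4-methoxyphenyl)methoxy]methyl}-6-[(triethylsilyl)oxy]hept-1-en-4-yn-1-yl]oxolan-2-one (carbinol epimers) | O=C1C[C@H]([C@@H](COC(c2ccccc2)(c2ccccc2)c2ccccc2)O[Si](C)(C)C(C)(C)C)[C@@H](O1)/C=C(/COCc1ccc(OC)cc1)C(O)C#CC(C)O[Si](CC)(CC)CC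
F13 | step 11 | (4S,5S)-4-[(1S)-1-[(tert-butyldimethylsilyl)oxy]-2-(triphenylmethoxy)ethyl]-5-[(1Z)-2-{[(4-methoxyphenyl)methoxy]methyl}-3-oxo-6-[(triethylsilyl)oxy]hept-1-en-4-yn-1-yl]oxolan-2-one (epimers at the silyloxy carbon) | O=C1C[C@H]([C@@H](COC(c2ccccc2)(c2ccccc2)c2ccccc2)O[Si](C)(C)C(C)(C)C)[C@@H](O1)/C=C(/COCc1ccc(OC)cc1)C(=O)C#CC(C)O[Si](CC)(CC)CC
F14 | step 16 | tert-butyldimethylsilyl ketene acetal of 26 (C11=C12, O-silylated lactone) | C1=C(O[Si](C)(C)C(C)(C)C)O[C@H]2/C=C(/COCc4ccc(OC)cc4)C3=CC(=O)[C@@](C)(C[C@@H](O[Si](C)(C)C(C)(C)C)[C@@H]12)O3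
F15 | step 16 | 11-[(phenylsulfanyl)methyl] derivative of 26 (C11 epimers) | C(Sc1ccccc1)C1C(=O)O[C@H]2/C=C(/COCc4ccc(OC)cc4)C3=CC(=O)[C@@](C)(C[C@@H](O[Si](C)(C)C(C)(C)C)[C@@H]12)O3
F16 | step 16 | 11-[(phenylsulfinyl)methyl] derivative of 26 (sulfoxide, stereoisomer mixture) | C(S(=O)c1ccccc1)C1C(=O)O[C@H]2/C=C(/COCc4ccc(OC)cc4)C3=CC(=O)[C@@](C)(C[C@@H](O[Si](C)(C)C(C)(C)C)[C@@H]12)O3
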